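**Retrosynthetic overview**
1. Target ⇒ acyclic acetoxy acid with a terminal diene and a vinyl group, closed by ring-closing metathesis at C2=C3; the ten-membered carbocycle is formed last (the furan is bought in).
2. Acetoxy acid ⇒ primary alkyl iodide + pent-4-en-2-yn-1-ol + CO2 + Ac2O: a one-flask anti-carbomagnesiation / carboxylation / O-acetylation makes C5–C6, C4–C18 and the acetate C–O bond, and fixes the tetrasubstituted Z-alkene.
3. Iodide ⇒ dialkylated δ-lactone (temporary six-membered ring, formed first) by reduction, E-selective dienylation and iodination; quaternary C9 by enolate alkylation anti to the C8 methyl.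
4. δ-Lactone ⇒ 3-methylglutaric anhydride: the absolute configuration is created in one enantioselective C–O bond formation (catalytic desymmetrising methanolysis), which controls every later stereocentre.
5. Ring order: δ-lactone (steps 1–2) → opened (step 7) → cyclodecatriene (step 11).

Atom labels: ring carbons C1–C10 with C4 bearing CO2H (C18), C5 bearing CH2OAc (C19), C8 bearing CH3, C9 bearing CH3 and the 2-(furan-3-yl)ethyl chain; C1=C10 is E, C2=C3 is Z, C4=C5 is Z; the target is (8R,9S).

Assumption: (DHQ)2AQN delivers the (R)-hemiester 2; if it gives the (S)-enantiomer, the pseudoenantiomeric (DHQD)2AQN is used under the same conditions.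

**Route**

Step 1
Reactants: 1 3-methylglutaric anhydride
Product: 2 (3R)-5-methoxy-3-methyl-5-oxopentanoic acid
Conditions: (DHQ)2AQN (10 mol %), MeOH (10 equiv), Et2O, −40 °C
Reagents that add atoms: methanol, CO
Why: Organocatalytic desymmetrisation (enantioselective alcoholysis of a prochiral cyclic anhydride): the quinuclidine nitrogen delivers methanol to one enantiotopic carbonyl, so the new ester C–O bond creates the C8 stereocentre (about 90–95% ee expected), the only centre set by a chiral agent in the route.

Step 2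
Reactants: 2 (3R)-5-methoxy-3-methyl-5-oxopentanoic acid
Product: 4 (4R)-4-methyloxan-2-one, via hydroxy ester 3 (not isolated)
Conditions: BH3·SMe2, THF, 0 → 23 °C; H2O; then TsOH·H2O (cat.), toluene, 60 °C
Reagents that add atoms: none
Why: Chemoselective borane reduction of the carboxylic acid beside the methyl ester, then acid-catalysed lactonisation with loss of methanol; the stereocentre is untouched, and because the acid arm is reduced the (R)-hemiester gives the (R)-lactone.

Step 3
Reactants: 4 (4R)-4-methyloxan-2-one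
Product: 6 (3S,4R)-3,4-dimethyloxan-2-one, via lithium enolate 5 (not isolated)
Conditions: LiN(i-Pr)2, THF, −78 °C; MeI, −78 → −40 °C
Reagents that add atoms: iodomethane, CI
Why: Lactone enolate alkylation; methyl enters anti to the C4 methyl (trans product), but this centre is planarised again in step 5, so only monoalkylation matters.

Step 4
Reactants: 7 2-(furan-3-yl)ethanol
Product: 8 3-(2-iodoethyl)furan
Conditions: PPh3, I2, imidazole, CH2Cl2, 0 → 23 °C
Reagents that add atoms: iodine, II
Why: Appel-type iodination of a primary alcohol under neutral conditions that the acid-sensitive furan tolerates.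

Step 5
Reactants: 6 (3S,4R)-3,4-dimethyloxan-2-one; 8 3-(2-iodoethyl)furan
Product: 10 (3S,4R)-3-[2-(furan-3-yl)ethyl]-3,4-dimethyloxan-2-one, via lithium enolate 9 (not isolated)
Conditions: LiN(i-Pr)2, THF, −78 °C; 8, DMPU, −78 → −20 °C
Reagents that add atoms: none
Why: Alkylation of the tetrasubstituted lactone enolate: the iodide approaches anti to the pseudoaxial C4 methyl of the half-chair enolate, which sets quaternary C9 with the two methyl groups cis (dr ≥ 10:1 expected).

Step 6
Reactants: 10 (3S,4R)-3-[2-(furan-3-yl)ethyl]-3,4-dimethyloxan-2-one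
Product: 11 (3S,4R)-3-[2-(furan-3-yl)ethyl]-3,4-dimethyloxan-2-ol (lactol, anomeric mixture)
Conditions: i-Bu2AlH (1.1 equiv), CH2Cl2, −78 °C; aqueous potassium sodium tartrate
Reagents that add atoms: none
Why: Partial reduction of a hindered lactone stops at the lactol because the tetrahedral aluminate is stable at −78 °C.

Step 7
Reactants: 11 lactol
Product: 12 (3R,4S,5E)-4-[2-(furan-3-yl)ethyl]-3,4-dimethylocta-5,7-dien-1-ol
Conditions: Ph2P(O)CH2CH=CH2 (2.2 equiv), n-BuLi (2.2 equiv), THF–HMPA, −78 → 23 °C
Reagents that add atoms: allyl(diphenyl)phosphine oxide, C=CCP(=O)(c1ccccc1)c1ccccc1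
Why: Horner–Wittig olefination of the ring-opened hydroxy aldehyde with the α-lithiated allylphosphine oxide; syn-elimination of lithium diphenylphosphinate from the adduct, reinforced by the bulk of the neighbouring quaternary carbon, gives the E-configured C10=C1 bond of the terminal diene.

Step 8
Reactants: 12 dienol
Product: 13 (3E,5S,6R)-5-[2-(furan-3-yl)ethyl]-8-iodo-5,6-dimethylocta-1,3-diene
Conditions: PPh3, I2, imidazole, CH2Cl2, 0 °C, dark
Reagents that add atoms: iodine, II
Why: Appel-type iodination of the unhindered primary alcohol; the preformed iodophosphonium salt leaves no free iodine to attack the diene or furan.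

Step 9
Reactants: 14 prop-2-yn-1-ol; 15 bromoethene
Product: 16 pent-4-en-2-yn-1-ol
Conditions: PdCl2(PPh3)2 (2 mol %), CuI (4 mol %), i-Pr2NH, THF, 0 → 23 °C
Reagents that add atoms: none
Why: Sonogashira coupling of a terminal alkyne with a vinyl bromide gives the conjugated enynol in one step.

Step 10
Reactants: 13 iodide; 16 pent-4-en-2-yn-1-ol
Product: 22 (2Z,6R,7S,8E)-3-[(acetyloxy)methyl]-2-ethenyl-7-[2-(furan-3-yl)ethyl]-6,7-dimethylundeca-2,8,10-trienoic acid, via alkyllithium 17 (not isolated), via Grignard reagent 18 (not isolated), via chloromagnesium alkoxide 19 (not isolated), via oxamagnesacycle 20 (not isolated), via magnesium carboxylate 21 (not isolated)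
Conditions: 13, t-BuLi (2.05 equiv), Et2O–pentane, −100 °C, 3 min, then MgBr2·OEt2, −100 → −20 °C; add to 16 (1.2 equiv)/i-PrMgCl (1.2 equiv)/CuI (10 mol %), THF, 0 → 23 °C; CO2 (1 atm), 0 °C; Ar purge; Ac2O, −20 → 0 °C; aqueous AcOH
Reagents that add atoms: carbon dioxide, O=C=O; acetic anhydride, CC(=O)OC(C)=O
Why: Proposed new method: a one-flask copper-catalysed anti-carbomagnesiation of a conjugated enynol, carboxylation and chemoselective O-acetylation; the magnesium alkoxide directs trans-addition so that C6 adds to the alkyne carbon next to CH2O and magnesium sits on the vinyl-bearing carbon inside a five-membered oxamagnesacycle (C6 cis to vinyl, CH2O cis to Mg), CO2 inserts into the vinyl C–Mg bond with retention, and the resulting dianion has no electrophilic acyl group and cannot lactonise, so Ac2O, which acylates the alkoxide far faster than the carboxylate, forms the acetate C–O bond and locks the Z-hydroxy acid open before any proton is added; the closest known reaction is the copper-catalysed carbomagnesiation of propargylic alcohols with CO2 trapping (Duboudin–Jousseaume), which after acidic work-up gives butenolides and has not been shown with enynols or with acylative interception.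

Step 11
Reactants: 22 seco acid
Product: 23 (1(10)Z,2Z,4E,6S,7R)-10-[(acetyloxy)methyl]-6-[2-(furan-3-yl)ethyl]-6,7-dimethylcyclodeca-1(10),2,4-triene-1-carboxylic acid (target CNP0110626.2)
Conditions: second-generation Hoveyda–Grubbs catalyst RuCl2(H2IMes)(=CH–C6H4–2-O-i-Pr) (10 mol %), CH2Cl2 (0.5 mM), 40 °C, Ar sparge
Reagents that add atoms: none
Why: Ring-closing metathesis of the two terminal alkenes (the internal diene alkene is shielded by quaternary C9 and the tetrasubstituted alkene is inert) with loss of ethene; the new C2=C3 bond is expected to be Z, as found in the natural ten-membered ring, and 40 °C is kept to avoid 6π-electrocyclisation of the triene.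

**Compound list**
1 | 3-methylglutaric anhydride (4-methyloxane-2,6-dione) | CC1CC(=O)OC(=O)C1 | starting material
2 | (3R)-5-methoxy-3-methyl-5-oxopentanoic acid | COC(=O)C[C@H](C)CC(=O)O | intermediate
3 | methyl (3R)-5-hydroxy-3-methylpentanoate | COC(=O)C[C@H](C)CCO | intermediate
4 | (4R)-4-methyloxan-2-one | O=C1C[C@H](C)CCO1 | intermediate
5 | lithium (4R)-4-methyl-5,6-dihydro-4H-pyran-2-olate (enolate of 4) | [Li]OC1=C[C@H](C)CCO1 | intermediate
6 | (3S,4R)-3,4-dimethyloxan-2-one | O=C1[C@@H](C)[C@H](C)CCO1 | intermediate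
7 | 2-(furan-3-yl)ethanol | OCCc1ccoc1 | starting material
8 | 3-(2-iodoethyl)furan | ICCc1ccoc1 | intermediate
9 | lithium (4R)-3,4-dimethyl-5,6-dihydro-4H-pyran-2-olate (enolate of 6) | [Li]OC1=C(C)[C@H](C)CCO1 | intermediate
10 | (3S,4R)-3-[2-(furan-3-yl)ethyl]-3,4-dimethyloxan-2-one | O=C1[C@@](C)(CCc2ccoc2)[C@H](C)CCO1 | intermediate
11 | (3S,4R)-3-[2-(furan-3-yl)ethyl]-3,4-dimethyloxan-2-ol (anomeric mixture) | OC1[C@@](C)(CCc2ccoc2)[C@H](C)CCO1 | intermediate
12 | (3R,4S,5E)-4-[2-(furan-3-yl)ethyl]-3,4-dimethylocta-5,7-dien-1-ol | OCC[C@@H](C)[C@](C)(CCc1ccoc1)/C=C/C=C | intermediate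
13 | (3E,5S,6R)-5-[2-(furan-3-yl)ethyl]-8-iodo-5,6-dimethylocta-1,3-diene | ICC[C@@H](C)[C@](C)(CCc1ccoc1)/C=C/C=C | intermediate
14 | prop-2-yn-1-ol | C#CCO | starting material
15 | bromoethene | C=CBr | starting material
16 | pent-4-en-2-yn-1-ol | C=CC#CCO | intermediate
17 | [(3R,4S,5E)-4-[2-(furan-3-yl)ethyl]-3,4-dimethylocta-5,7-dien-1-yl]lithium | [Li]CC[C@@H](C)[C@](C)(CCc1ccoc1)/C=C/C=C | intermediate
18 | [(3R,4S,5E)-4-[2-(furan-3-yl)ethyl]-3,4-dimethylocta-5,7-dien-1-yl]magnesium bromide | Br[Mg]CC[C@@H](C)[C@](C)(CCc1ccoc1)/C=C/C=C | intermediate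
19 | chloromagnesium pent-4-en-2-yn-1-olate | C=CC#CCO[Mg]Cl | intermediate
20 | 3-ethenyl-4-[(3R,4S,5E)-4-[2-(furan-3-yl)ethyl]-3,4-dimethylocta-5,7-dien-1-yl]-2,5-dihydro-1,2-oxamagnesole (alkyl chain and vinyl cis) | C=CC1=C(CC[C@@H](C)[C@](C)(CCc2ccoc2)/C=C/C=C)CO[Mg]1 | intermediate
21 | magnesium (2Z,6R,7S,8E)-2-ethenyl-7-[2-(furan-3-yl)ethyl]-6,7-dimethyl-3-(oxidomethyl)undeca-2,8,10-trienoate (seven-membered chelate) | C=CC1=C(CC[C@@H](C)[C@](C)(CCc2ccoc2)/C=C/C=C)CO[Mg]OC1=O | intermediate
22 | (2Z,6R,7S,8E)-3-[(acetyloxy)methyl]-2-ethenyl-7-[2-(furan-3-yl)ethyl]-6,7-dimethylundeca-2,8,10-trienoic acid | CC(=O)OC/C(CC[C@@H](C)[C@](C)(CCc1ccoc1)/C=C/C=C)=C(C(=O)O)/C=C | intermediate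
23 | (1(10)Z,2Z,4E,6S,7R)-10-[(acetyloxy)methyl]-6-[2-(furan-3-yl)ethyl]-6,7-dimethylcyclodeca-1(10),2,4-triene-1-carboxylic acid | CC(=O)OC/C1=C(C(=O)O)/C=C\C=C\[C@@](C)(CCc2ccoc2)[C@H](C)CC1 | target

**Step count**
Total: 11 steps. Longest linear sequence: 9 steps (1, 2, 3, 5, 6, 7, 8, 10, 11).

**Three steps most likely to fail, with fallbacks**

Step 7 (dienylation of the hindered lactol). The α-quaternary aldehyde is revealed only in small equilibrium concentration, and α/γ attack of the allyl anion or incomplete elimination may lower yield or E-selectivity. The fallback sets out from lactol 11 and comes back at dienol 12. Takai–Utimoto iodo-olefination (CrCl2, CHI3, THF–dioxane, 23 °C) gives the (E)-vinyl iodide alcohol F1. Suzuki–Miyaura coupling with potassium vinyltrifluoroborate (PdCl2(dppf), Cs2CO3, THF–H2O, 60 °C) then gives 12, so the diene is built by cross-coupling instead of carbonyl olefination.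

Step 10 (the proposed new step). The main risks are:
- 5-exo cyclisation of alkyllithium 17 onto the diene before transmetalation, which is why the exchange is run at −100 °C for 3 min;
- an unknown regiochemical course of the carbomagnesiation with an enynol;
- acylation of the carboxylate before the alkoxide, which would give the butenolide.

The fallback uses only known reactions, sets out from iodide 13 and comes back at seco acid 22. E2 elimination with KOt-Bu (THF, 0 °C) gives the terminal alkene F2. Hydroboration with 9-BBN (THF, 0 → 23 °C, selective for the isolated monosubstituted alkene over the conjugated diene) gives the B-alkyl borane F3, used directly. B-alkyl Suzuki–Miyaura coupling with 3,4-dibromofuran-2(5H)-one (PdCl2(dppf), AsPh3, Cs2CO3, DMF–THF–H2O), regioselective at the β-carbon, gives the bromobutenolide F4. Stille coupling with Bu3SnCH=CH2 (Pd(PPh3)4, CuI, DMF, 50 °C) gives the vinyl butenolide F5. Saponification with NaOH (1 equiv, THF–H2O), evaporation, and acetylation of the dry sodium hydroxy-carboxylate (Ac2O, pyridine, 0 °C), the sequence used to turn phthalide into 2-(acetoxymethyl)benzoic acid, then gives 22.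

Step 11 (ring-closing metathesis). A strained E,Z,Z-cyclodecatriene must form from two conjugated termini. The free acid or the allylic acetate may chelate the ruthenium alkylidene, and oligomerisation competes. The fallback sets out from seco acid 22 and comes back at target 23, closing the ring on a cis-locked lactone and releasing acid and acetate only afterwards. Methanolysis of the acetate (K2CO3, MeOH) and acidification to pH 2 lactonise 22 to the vinyl butenolide F5 already described. Ring-closing metathesis of this acid-free substrate, whose two ring-forming arms are held cis on a planar five-membered ring (same catalyst, CH2Cl2, 40 °C), gives the macrocyclic butenolide F6. NaOH (1 equiv) followed by Ac2O and pyridine, as above, gives 23.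

**Further compounds**
F1 | step 7 | (3R,4S,5E)-4-[2-(furan-3-yl)ethyl]-6-iodo-3,4-dimethylhex-5-en-1-ol | OCC[C@@H](C)[C@](C)(CCc1ccoc1)/C=C/I
F2 | step 10 | (3E,5R,6R)-5-[2-(furan-3-yl)ethyl]-5,6-dimethylocta-1,3,7-triene | C=C[C@@H](C)[C@](C)(CCc1ccoc1)/C=C/C=C
F3 | step 10 | 9-[(3R,4S,5E)-4-[2-(furan-3-yl)ethyl]-3,4-dimethylocta-5,7-dien-1-yl]-9-borabicyclo[3.3.1]nonane | C=C/C=C/[C@@](C)(CCc1ccoc1)[C@H](C)CCB1C2CCCC1CCC2
F4 | step 10 | 3-bromo-4-[(3R,4S,5E)-4-[2-(furan-3-yl)ethyl]-3,4-dimethylocta-5,7-dien-1-yl]furan-2(5H)-one | BrC1=C(CC[C@@H](C)[C@](C)(CCc2ccoc2)/C=C/C=C)COC1=O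
F5 | step 10 | 3-ethenyl-4-[(3R,4S,5E)-4-[2-(furan-3-yl)ethyl]-3,4-dimethylocta-5,7-dien-1-yl]furan-2(5H)-one | C=CC1=C(CC[C@@H](C)[C@](C)(CCc2ccoc2)/C=C/C=C)COC1=O
F6 | step 11 | (6R,7S,8E,10Z)-7-[2-(furan-3-yl)ethyl]-6,7-dimethyl-4,5,6,7-tetrahydrocyclodeca[c]furan-1(3H)-one | O=C1OCC2=C1/C=C\C=C\[C@@](C)(CCc3ccoc3)[C@H](C)CC2
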